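Numbering used below: ring A is the pentyl-bearing benzoic acid ring (C1 carboxyl carbon, C2 hydroxyl, C4 ester oxygen, C6 pentyl). Ring B is the acyl ring (C1' ester carbonyl, C2' hydroxyl, C4' methoxy, C6' methyl).

## Analysis of the target

Compound 13 is a depside: two separate benzene rings joined by one aryl ester, with no fused or saturated ring and no stereocenter. Ring A is a 2-hydroxy-6-pentylbenzoic acid acylated on its C4 oxygen, and ring B is a 2-hydroxy-4-methoxy-6-methylbenzoyl unit, so both rings carry the resorcinol pattern of olivetol 1 and methyl orsellinate 3. The sensitive groups are the depside ester, which hydroxide, alkoxides and amines cleave, and the C1 carboxyl of ring A. That carboxyl sits between the C2 hydroxyl and the C6 pentyl chain, ortho and para to oxygen, and is lost as CO2 on heating or in acid. It therefore cannot be freed from an ordinary ester by base, nor carried through hot or acidic steps. Three phenolic oxygens of one kind (C2–O and C4–O of ring A, C2'–O of ring B) and the C4' methyl ether also have to be told apart, and C1 is the most crowded carbon of ring A. The strategy rests on C1 of ring A being para to the C4 oxygen and ortho to the C2 oxygen, the site an electrophilic halogen attacks in 1, so that a bromine placed there can be exchanged for CO2 at a cathode, without base or heat, and the labile acid exists only in the last two steps.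

## Retrosynthetic reasoning

**13 to 12.** The two O–CH2Ph bonds at C2–O and C2'–O are cut last. Benzyl ethers are chosen because they come off together under neutral conditions at room temperature, whereas base, heat or strong acid would be tolerated by neither the depside ester nor the decarboxylation-prone acid. The forward step must free two phenols and touch nothing else.

**12 to 10 and 11.** The C1–CO2H bond of ring A is cut, giving the aryl bromide 10 and carbon dioxide 11. Cutting here keeps the carboxyl out of every earlier step, so no carboxyl protecting group is needed and no ester has to be cleaved beside the depside link. A disconnection at the depside ester with the carboxyl already in place would need a carboxyl ester that is later removed selectively. The forward reaction must turn C–Br into C–CO2H at a carbon flanked by benzyloxy and pentyl, in the presence of an aryl ester and two benzyl ethers. Nickel catalysis at a cathode with a sacrificial anode does this at room temperature and without base.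

**10 to 9 and 5.** The O–benzyl bond at the C2 oxygen of ring A is cut, giving the bromophenol 9 and benzyl bromide 5. The benzyl group goes on after the ester because the small, reactive 5 can reach the hydroxyl beside bromine, which the bulky acyl group avoids.

**9 to 2 and 7 (through 8).** The depside C(=O)–O bond is cut, giving the bromoresorcinol 2 and the ring B acid 7, activated as its chloride 8. This is plain acyl substitution, so the risk of the route is not spent here. The forward step must choose between two hydroxyls of 2. The hydroxyl para to bromine has two ortho hydrogens, while the other is shielded by the ortho bromine, and 8 is itself di-ortho-substituted.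

**2 to 1.** The C–Br bond is cut, giving olivetol 1. In 1 the two positions para to a hydroxyl are equivalent by symmetry, so a single electrophilic bromination marks the future C1. The bromine goes on before ring B is attached because the electron-rich ring B would otherwise compete.

**7 to 6 to 4 to 3 (and 5).** Ring B is taken back through ester hydrolysis, O-benzylation at C2'–O with 5, and O-methylation at C4'–O to methyl orsellinate 3. The C2' hydroxyl of 3 is hydrogen-bonded to the ester carbonyl, so the C4' hydroxyl is alkylated first and the order methyl then benzyl needs no extra protecting group.

## Alternatives that were turned down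

Alternative 1: Ring A is cut at C1–C6 and C2–C3 and built from (E)-non-3-en-2-one A2 and dibenzyl malonate A3.
- Key step: with the sodium alkoxide matching the ester, A3 adds to the pentyl-bearing enone carbon of A2, and the methyl ketone enolate then closes onto one ester group of the malonate unit. This gives racemic benzyl trans-2,4-dioxo-6-pentylcyclohexane-1-carboxylate A1. The C4 enol oxygen of A1 would then be acylated with 8, the ring dehydrogenated to the arene, and the benzyl groups removed.
- For it: the carboxyl carbon is present from the first step, so no bond has to be made at the crowded C1 late. The annulation of A2 with A3 forms two skeletal bonds and the ring in one flask and fixes the substitution pattern by construction. On certainty about C1 this alternative is stronger than the chosen route.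
- Against it: A1 offers two enolisable oxygens (C2 and C4) and two nucleophilic carbons (C1 and C3), so acylation at the C4 oxygen alone is not assured. Enol esters of cyclic 1,3-diones are vinylogous anhydrides that pass their acyl group on to carbon or to any nucleophile. The dehydrogenation needs an oxidant or a halogenation–elimination sequence in the presence of the electron-rich ring B and the labile enol ester. The two stereocenters of A1 are made only to be destroyed.
- Comparison: the step count is about the same (annulation, acylation, aromatisation, deprotection, plus three steps to 7). The chosen route gives up the certainty at C1 but buys both rings as arenes, needs no change of oxidation level, and forms the depside bond on an ordinary phenol.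

Alternative 2: Ring B is cut at C1'–C6' and traced to an open-chain triketo ester.
- Key step: benzyl 2,4-dihydroxy-6-pentylbenzoate A6 would carry a 3,5,7-trioxooctanoyl group on its C4 oxygen, as in benzyl 2-hydroxy-6-pentyl-4-[(3,5,7-trioxooctanoyl)oxy]benzoate A5. Aldol addition of chain C2 to the C7 ketone and loss of water would give benzyl 4-(2,4-dihydroxy-6-methylbenzoyl)oxy-2-hydroxy-6-pentylbenzoate A4. Methylation of the only non-chelated phenol of A4 (C4'–OH) and hydrogenolysis of its benzyl ester would finish.
- For it: it follows the biosynthetic logic and needs no protecting group on ring B. The ring A carboxyl is held as a benzyl ester throughout, and the late methylation of A4 is guided by hydrogen bonding. On protecting-group economy it is stronger than the chosen route.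
- Against it: an aryl ester is a poor place to run polyketide cyclisations. In A5 the C5 enol oxygen can close onto C1 and expel the ring A phenoxide as a pyranone forms, and Claisen closure from C6 to C1 expels it as well. The depside bond is therefore at risk in the very step meant to build ring B. A5 must be made by ketene-type acylation of A6 and cannot be stored, and A6 must first be made from 1 by carboxylation and benzylation.
- Comparison: it is longer and less certain, and it builds a ring that can be bought as 3. The chosen route forms the ester from a stable, isolable acid, 7, by ordinary acyl substitution.

Alternative 3: Both bonds at the depside carbonyl (C1'–C(=O) and C(=O)–O) are cut, giving three components.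
- Key step: a palladium catalyst with a wide-bite-angle bisphosphine would join 2-iodo-1,5-dimethoxy-3-methylbenzene A8, carbon monoxide A9 and the free C4 hydroxyl of A6. The product is benzyl 4-(2,4-dimethoxy-6-methylbenzoyl)oxy-2-hydroxy-6-pentylbenzoate A7. Chelation-controlled cleavage of the C2' methyl ether of A7 and hydrogenolysis of its benzyl ester would follow.
- For it: it is the most convergent plan, making two bonds in one step with no ring B acid, no saponification and no acid chloride. If A6 is at hand it is shorter than the chosen route by two or three steps, so on step count it is stronger.
- Against it: the acylpalladium intermediate is di-ortho-substituted and must be captured by a phenoxide, a weak partner, at elevated temperature with base and under A9. Under those conditions the depside A7 can undergo ester exchange, and loss of iodine from A8 competes. A Lewis acid must then distinguish the C2' from the C4' methyl ether of A7 while sparing its ester. A6 still requires an early carboxylation of 1 at the same C1.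
- Comparison: the chosen route is longer. In return, its one uncertain metal-mediated step runs on a substrate with a single reactive site, at room temperature and without base, and the route ends with neutral hydrogenolysis instead of a Lewis-acid demethylation.

Key step: step 7

## Route

Step 1
Reactants: 1 olivetol (5-pentylbenzene-1,3-diol)
Product: 2 4-bromo-5-pentylbenzene-1,3-diol
Conditions: NBS (1.0 equiv, in portions), MeCN, −20 → 0 °C
Reagents that add atoms: N-bromosuccinimide, O=C1CCC(=O)N1Br
Why: Electrophilic aromatic bromination of a resorcinol; attack para to one hydroxyl and ortho to the other (C4, equivalent to C6 by symmetry) is favoured over attack at C2, which is only ortho to both. Low temperature and no excess of reagent should hold the reaction at the monobromide.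

Step 2
Reactants: 3 methyl orsellinate (methyl 2,4-dihydroxy-6-methylbenzoate)
Product: 4 methyl 2-hydroxy-4-methoxy-6-methylbenzoate
Conditions: MeI (1.1 equiv), K2CO3 (1.1 equiv), acetone, reflux
Reagents that add atoms: iodomethane, CI
Why: Williamson ether synthesis; the C2' hydroxyl is held in a hydrogen bond to the ester carbonyl and is less acidic and less nucleophilic, so one equivalent of base and MeI should alkylate only the C4' hydroxyl.

Step 3
Reactants: 4 methyl 2-hydroxy-4-methoxy-6-methylbenzoate; 5 benzyl bromide
Product: 6 methyl 2-(benzyloxy)-4-methoxy-6-methylbenzoate
Conditions: BnBr, K2CO3, DMF, 60 °C
Reagents that add atoms: none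
Why: Williamson benzylation of the remaining chelated phenol, which needs the more polar solvent and gentle heat; no other nucleophilic site is present.

Step 4
Reactants: 6 methyl 2-(benzyloxy)-4-methoxy-6-methylbenzoate
Product: 7 2-(benzyloxy)-4-methoxy-6-methylbenzoic acid
Conditions: KOH, DMSO/H2O (4:1), 90 °C; then 1 M HCl, 0 °C
Reagents that add atoms: potassium hydroxide, [K+].[OH-] (the hydroxide oxygen becomes the carboxyl OH by acyl–oxygen cleavage)
Why: Saponification of a di-ortho-substituted benzoate is slow but should proceed in hot aqueous DMSO, where hydroxide is poorly solvated. The benzyl and methyl ethers are inert to base, and cold acidification avoids decarboxylation of the electron-rich acid.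

Step 5
Reactants: 7 2-(benzyloxy)-4-methoxy-6-methylbenzoic acid; 2 4-bromo-5-pentylbenzene-1,3-diol
Product: 9 4-bromo-3-hydroxy-5-pentylphenyl 2-(benzyloxy)-4-methoxy-6-methylbenzoate, via 2-(benzyloxy)-4-methoxy-6-methylbenzoyl chloride 8 (not isolated)
Conditions: (COCl)2, cat. DMF, CH2Cl2, 0 °C → rt, evaporate; then 2 (1.2 equiv), pyridine, cat. DMAP, CH2Cl2, 0 °C → rt
Reagents that add atoms: oxalyl chloride, O=C(Cl)C(=O)Cl (supplies the chlorine of 8 only; no atom of it stays in 9)
Why: Acid chloride formation through the Vilsmeier-type chloroiminium salt, then DMAP-catalysed O-acylation of a neutral phenol. The hydroxyl of 2 para to bromine has two ortho hydrogens, whereas the other is shielded by the ortho bromine and is the less nucleophilic one, and the acyl donor is itself di-ortho-substituted, so the ester should form at the oxygen para to bromine. A slight excess of 2 suppresses the diester.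

Step 6
Reactants: 9 4-bromo-3-hydroxy-5-pentylphenyl 2-(benzyloxy)-4-methoxy-6-methylbenzoate; 5 benzyl bromide
Product: 10 3-(benzyloxy)-4-bromo-5-pentylphenyl 2-(benzyloxy)-4-methoxy-6-methylbenzoate
Conditions: BnBr, K2CO3, DMF, rt
Reagents that add atoms: none
Why: Williamson benzylation of an ortho-bromophenol, acidic enough for carbonate at room temperature. The depside ester is a di-ortho-substituted benzoate whose carbonyl is shielded against attack by phenoxide, so acyl transfer should not compete, and the aryl bromide is inert.

Step 7
Reactants: 10 3-(benzyloxy)-4-bromo-5-pentylphenyl 2-(benzyloxy)-4-methoxy-6-methylbenzoate; 11 carbon dioxide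
Product: 12 2-(benzyloxy)-4-{[2-(benzyloxy)-4-methoxy-6-methylbenzoyl]oxy}-6-pentylbenzoic acid
Conditions: NiBr2 (10 mol%), 2,2'-bipyridine (20 mol%), Bu4NBF4, dry DMF, CO2 (1 atm), Mg anode, carbon-felt cathode, undivided cell, constant current (about 2.2 F/mol), rt; then 1 M HCl, 0 °C
Reagents that add atoms: none
Why: The bipyridine complex of divalent nickel takes up two electrons at the cathode, and the resulting zerovalent nickel undergoes oxidative addition to the C1–Br bond of 10; one-electron reduction of the arylnickel bromide then gives an aryl species of monovalent nickel, which inserts CO2 into its Ni–C bond, and a last electron releases the carboxylate to the magnesium ions of the dissolving anode and returns zerovalent nickel. The closest known reaction type is the nickel–bipyridine-catalysed electrocarboxylation of aryl halides in DMF with a sacrificial magnesium anode, applied here to a bromide flanked by an alkoxy and an alkyl group. No ring is closed and no stereocenter is formed. Both partners, the C1–Br carbon and CO2, are electrophiles, and the cathode supplies the reversal of polarity, so neither a stoichiometric organometallic reagent nor base nor heat is needed and the new acid stays as its magnesium salt until a cold acidic work-up. The step needs chemoselectivity for the C–Br bond over the aryl ester, the benzyl ethers and simple reduction to C–H. The catalyst operates at a potential well short of that needed to reduce an aryl benzoate or the bromide directly, zerovalent nickel adds to C–Br far faster than to an ester C–O bond at room temperature, and dry CO2-saturated DMF leaves CO2 as the only electrophile for the aryl–nickel intermediate. The two ortho substituents slow oxidative addition but also block the usual side reaction of biaryl coupling between two arylnickel centres, and the ortho benzyloxy oxygen can assist by coordinating nickel. The site of carboxylation is fixed by the bromine from step 1, so no regiochemical question arises.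

Step 8
Reactants: 12 2-(benzyloxy)-4-{[2-(benzyloxy)-4-methoxy-6-methylbenzoyl]oxy}-6-pentylbenzoic acid
Product: 13 2-hydroxy-4-[(2-hydroxy-4-methoxy-6-methylbenzoyl)oxy]-6-pentylbenzoic acid (CNP0313373.0)
Conditions: H2 (1 atm), 10% Pd/C, EtOAc, rt
Reagents that add atoms: none
Why: Hydrogenolysis of two benzyl aryl ethers over Pd/C under neutral conditions; the aryl ester, the methyl ether and the arenes are not touched. A non-nucleophilic solvent and evaporation without heating protect the depside ester and the decarboxylation-prone acid.

## Compound list

1 | olivetol (5-pentylbenzene-1,3-diol) | CCCCCc1cc(O)cc(O)c1 | starting material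
2 | 4-bromo-5-pentylbenzene-1,3-diol | CCCCCc1cc(O)cc(O)c1Br | intermediate
3 | methyl orsellinate (methyl 2,4-dihydroxy-6-methylbenzoate) | Cc1cc(O)cc(O)c1C(=O)OC | starting material
4 | methyl 2-hydroxy-4-methoxy-6-methylbenzoate | COc1cc(C)c(C(=O)OC)c(O)c1 | intermediate
5 | benzyl bromide | BrCc1ccccc1 | starting material
6 | methyl 2-(benzyloxy)-4-methoxy-6-methylbenzoate | COc1cc(C)c(C(=O)OC)c(OCc2ccccc2)c1 | intermediate
7 | 2-(benzyloxy)-4-methoxy-6-methylbenzoic acid | COc1cc(C)c(C(=O)O)c(OCc2ccccc2)c1 | intermediate
8 | 2-(benzyloxy)-4-methoxy-6-methylbenzoyl chloride (formed in the flask, not isolated) | COc1cc(C)c(C(=O)Cl)c(OCc2ccccc2)c1 | intermediate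
9 | 4-bromo-3-hydroxy-5-pentylphenyl 2-(benzyloxy)-4-methoxy-6-methylbenzoate | CCCCCc1cc(OC(=O)c2c(C)cc(OC)cc2OCc2ccccc2)cc(O)c1Br | intermediate
10 | 3-(benzyloxy)-4-bromo-5-pentylphenyl 2-(benzyloxy)-4-methoxy-6-methylbenzoate | CCCCCc1cc(OC(=O)c2c(C)cc(OC)cc2OCc2ccccc2)cc(OCc2ccccc2)c1Br | intermediate
11 | carbon dioxide | O=C=O | starting material
12 | 2-(benzyloxy)-4-{[2-(benzyloxy)-4-methoxy-6-methylbenzoyl]oxy}-6-pentylbenzoic acid | CCCCCc1cc(OC(=O)c2c(C)cc(OC)cc2OCc2ccccc2)cc(OCc2ccccc2)c1C(=O)O | intermediate
13 | 2-hydroxy-4-[(2-hydroxy-4-methoxy-6-methylbenzoyl)oxy]-6-pentylbenzoic acid (CNP0313373.0) | CCCCCc1cc(OC(=O)c2c(C)cc(OC)cc2O)cc(O)c1C(=O)O | target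

## Step count and least certain steps

Total: 8 steps. Longest linear sequence: 7 steps (3 → 4 → 6 → 7 → 9 → 10 → 12 → 13). The ring A branch (1 → 2) joins at step 5 and runs 5 steps from 1.

**Step 7 (key step).** The crowded aryl–nickel centre may take up CO2 slowly. The aryl group could then be protonated by traces of water or by the electrolyte, giving reduction of C–Br to C–H. If oxidative addition lags, electrons may leak into the aryl ester and cleave the depside link. Fallback: from 10, bromine–lithium exchange with t-BuLi (2 equiv) in THF/Et2O at −100 °C should give [2-(benzyloxy)-4-{[2-(benzyloxy)-4-methoxy-6-methylbenzoyl]oxy}-6-pentylphenyl]lithium F1. This is quenched at that temperature with dry gaseous 11 and worked up with cold dilute HCl, returning to the route at 12. Exchange at the aryl bromide is faster than addition to a di-ortho-substituted benzoate at this temperature, and an aryllithium para to the ester oxygen has no intramolecular path to acyl migration.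

**Step 5.** The choice between the two hydroxyls of 2 rests only on steric shielding and a modest difference in nucleophilicity, so acylation at the hydroxyl beside bromine, or at both, may compete. Fallback: the hydroxyls are differentiated before bromination. From 1, monobenzylation with 5 (K2CO3, DMF, with 1 in excess and recovered) should give 3-(benzyloxy)-5-pentylphenol F2. Bromination with NBS in MeCN at −20 °C, para to the free hydroxyl, should give 3-(benzyloxy)-4-bromo-5-pentylphenol F3, with the isomer from attack para to the benzyloxy group removed by chromatography. Acylation of its single hydroxyl with 8 (pyridine, cat. DMAP) returns to the route at 10, bypassing steps 1, 5 and 6.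

**Step 1.** The first bromine deactivates the ring only weakly, so a second bromination at C6 may follow, and some attack at C2 cannot be excluded. Fallback: from 1, bromination is driven with two equivalents of NBS to the symmetric 4,6-dibromo-5-pentylbenzene-1,3-diol F4, a clean endpoint because both positions para to a hydroxyl are filled. One bromine is then removed by n-BuLi (3.1 equiv: two for the hydroxyls, one for a single bromine–lithium exchange) in THF at −78 °C with a methanol quench. This returns to the route at 2. The charge already on the ring and the limited amount of base should stop the exchange after one bromine.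

**Step 6.** The phenoxide of 9, or adventitious hydroxide, may attack the ester of another molecule, which would move or cleave the depside link. Fallback: from 9, Mitsunobu etherification with benzyl alcohol, PPh3 and DIAD in THF at 0 °C → rt, in which the phenol reacts as the acid component and no free phenoxide builds up. This returns to the route at 10 and makes no new compound (F0).

**Step 8.** Once the C2 hydroxyl is unmasked, protonation at C1 and loss of CO2 become easy. Decarboxylation may therefore set in if the mixture warms or stands over the catalyst, and one benzyl ether may be left on if the run is stopped early. Fallback: from 12, Lewis-acid debenzylation with BCl3 and pentamethylbenzene as cation scavenger in CH2Cl2 at −78 °C. Both benzyl ethers lie ortho to a carbonyl group and are activated by chelation, while the unchelated C4' methyl ether should stay. A cold, weakly acidic quench returns to the route at 13, with no new compound (F0).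

## Further compounds

F1 | step 7 | [2-(benzyloxy)-4-{[2-(benzyloxy)-4-methoxy-6-methylbenzoyl]oxy}-6-pentylphenyl]lithium | [Li]c1c(CCCCC)cc(OC(=O)c2c(C)cc(OC)cc2OCc2ccccc2)cc1OCc1ccccc1
F2 | step 5 | 3-(benzyloxy)-5-pentylphenol | CCCCCc1cc(O)cc(OCc2ccccc2)c1
F3 | step 5 | 3-(benzyloxy)-4-bromo-5-pentylphenol | CCCCCc1cc(O)cc(OCc2ccccc2)c1Br
F4 | step 1 | 4,6-dibromo-5-pentylbenzene-1,3-diol | CCCCCc1c(Br)c(O)cc(O)c1Br
F0 | step 6 | none | none
F0 | step 8 | none | none
A1 | alternative 1 | benzyl trans-2,4-dioxo-6-pentylcyclohexane-1-carboxylate (racemic, one enantiomer drawn) | CCCCC[C@@H]1CC(=O)CC(=O)[C@H]1C(=O)OCc1ccccc1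
A2 | alternative 1 | (E)-non-3-en-2-one | CCCCC/C=C/C(C)=O
A3 | alternative 1 | dibenzyl malonate | O=C(CC(=O)OCc1ccccc1)OCc1ccccc1
A4 | alternative 2 | benzyl 4-(2,4-dihydroxy-6-methylbenzoyl)oxy-2-hydroxy-6-pentylbenzoate | CCCCCc1cc(OC(=O)c2c(C)cc(O)cc2O)cc(O)c1C(=O)OCc1ccccc1
A5 | alternative 2 | benzyl 2-hydroxy-6-pentyl-4-[(3,5,7-trioxooctanoyl)oxy]benzoate | CCCCCc1cc(OC(=O)CC(=O)CC(=O)CC(C)=O)cc(O)c1C(=O)OCc1ccccc1
A6 | alternative 2 | benzyl 2,4-dihydroxy-6-pentylbenzoate | CCCCCc1cc(O)cc(O)c1C(=O)OCc1ccccc1
A7 | alternative 3 | benzyl 4-(2,4-dimethoxy-6-methylbenzoyl)oxy-2-hydroxy-6-pentylbenzoate | CCCCCc1cc(OC(=O)c2c(C)cc(OC)cc2OC)cc(O)c1C(=O)OCc1ccccc1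
A8 | alternative 3 | 2-iodo-1,5-dimethoxy-3-methylbenzene | COc1cc(C)c(I)c(OC)c1
A9 | alternative 3 | carbon monoxide | [C-]#[O+]
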